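The data come from a simulation from invented constants.

At 6.0 h we read the flask, which is the maple run followed on past its last reading.

| flask | substrate | reagent | temperature | remark | time |
|---|---|---|---|---|---|
| maple | 0.78 M | 0.78 M | −20 °C | the very flask that is asked about, followed so far |  |
| ash | 0.78 M | 0.52 M | −35 °C | run made earlier |  |
| flask | 0.78 M | 0.780 M | −20 °C |  | 6.0 h |

| run | time / h | target / % |
|---|---|---|
| maple | 0.250 | 22 |
| maple | 0.417 | 29 |
| maple | 0.667 | 40 |
| maple | 1.00 | 49 |
| maple | 1.50 | 53 |
| maple | 2.50 | 57 |
| maple | 4.00 | 63 |
| ash | 0.667 | 3 |
| ash | 1.00 | 11 |
| ash | 2.00 | 13 |
| ash | 3.00 | 18 |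
| ash | 4.00 | 22 |
| ash | 6.00 | 32 |
| ash | 8.00 | 32 |

(scatter of a reading: 2 percentage points)

- ochre: change nothing and wait 2.0 h more
- blue: at 6.0 h add reagent, 50.0% of the amount charged, then wait 2.0 h
- green: at 6.0 h raise the temperature by 25 K, then wait 2.0 h
- teal: at 6.0 h take out 90% of the target then present, then wait 2.0 h

- target that was removed still counts
- the numbers in the tables scatter by 2 percentage points (one standard deviation)
- additions bring no volume worth counting

* target, in percent of the substrate first charged, at 6.0 h
* what to do for the largest gain in target; "none" if nothing gains more than 2 percentage points (ochre / blue / green / teal / none)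
* target present, with what was taken out counted in, in percent of the substrate first charged, after blue
* target present, with what was taken out counted in, in percent of the substrate first charged, after teal

We read the maple table from the top. Its first row, 22% at 0.250 h, stands nearest the start, and the charges are equal, so target over what is left, per unit of time, gives 1.13 h⁻¹. This reading, which carries the scatter of that one row, is our starting rate constant, the share of substrate turned into target per hour with reagent at full charge, a pseudo-first-order constant. Our rule is that target forms at this constant times the share of substrate left times the share of reagent left.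

As a first answer, both shares fall together, which puts the last row at 81.9%, but the table says 63%. So we put that reading back in and go round again. If target were the one thing formed, 37.0% of each would stand at the last row and the rule would ask for 0.155 h⁻¹, while the last two rows climb by 0.0400 h⁻¹, which is less, though that slope carries the scatter of both readings. So something besides this step takes substrate or reagent, or uses up target.

Taking equal shares once more as an estimate, the slope gives us 18.8% of each at 4.00 h and 13.2% at 6.0 h. Our own figure for target at that time is therefore 68.6%. On our rule, waiting adds 3 percentage points, and blue, reckoned with reagent held steady, adds 10 points. The rule prices neither warming nor taking target out, so we back blue.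

The forecast, lower than ours at the time of reading, gave 64%, chose blue, and put blue at 81% and teal at 65%, holding that “Waiting, warming or removing target therefore gain almost nothing”.

The flask gives 62.2%. Green gains most, 17 points, while blue reaches 64.3% and teal 71.7%.

    substrate + reagent → target (k = 3.83 × 10⁻⁴ L mol⁻¹ s⁻¹, Ea = 69.0 kJ mol⁻¹)
    substrate → side product (k = 3.40 × 10⁻⁵ s⁻¹, Ea = 79.0 kJ mol⁻¹)
    2 substrate → self-condensation product (k = 1.30 × 10⁻⁸ L mol⁻¹ s⁻¹, Ea = 68.0 kJ mol⁻¹)
    target ⇌ isomer of the product (K = 0.278, k = 4.01 × 10⁻⁵ s⁻¹, Ea = 79.0 kJ mol⁻¹, ΔH = −59.0 kJ mol⁻¹)
    (constants at −20 °C)

At 0.623 h target in the flask is made 8.16 times faster than it is used up, each step taken net, but at 6.00 h the figure is 1.53, still above one. The shares at that time are unequal, substrate 4.68% and reagent 21.9%, and on them our starting rate constant gives 0.0116 h⁻¹. The neighbour flask with 0.47 M of substrate and the same reagent charge holds 67.7% target, with substrate at 1.18% and reagent at 48.7%, and there the same rule, as a share of that flask's own substrate charge per hour, gives 0.00649 h⁻¹.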